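The runs were computed for an exercise; the scatter is artificial.

Start from a small charge: in the teal run 0.12 M of electrophile meets 0.237 M of nucleophile, and electrophile is down to 5 % of its charge at 1.50 min. The grey and violet runs, each with 0.25 M of electrophile, flatten instead. At the last reading, the electrophile lost per nucleophile charged is 0.979 in the grey run and 1.01 in the violet run, so count one to one within the scatter.

| flask | electrophile | nucleophile | remark | time |
|---|---|---|---|---|
| grey | 0.25 M | 0.12 M | run made earlier |  |
| violet | 0.25 M | 0.18 M | run made earlier |  |
| teal | 0.12 M | 0.237 M | run made earlier |  |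
| flask | 0.25 M | 0.237 M |  | 8.0 min |

| run | time / min | electrophile / % | target / % |
|---|---|---|---|
| grey | 1.33 | 65 | 1 |
| grey | 2.50 | 55 | 1 |
| grey | 4.00 | 51 | 2 |
| grey | 5.00 | 54 | 2 |
| grey | 6.00 | 53 | 1 |
| violet | 0.500 | 55 | 5 |
| violet | 1.50 | 49 | 0 |
| violet | 3.00 | 42 | 1 |
| violet | 5.00 | 27 | 0 |
| violet | 6.00 | 27 | 2 |
| teal | 0.500 | 14 | 14 |
| teal | 1.50 | 5 | 2 |
| teal | 3.00 | 0 | 0 |
| teal | 5.00 | 0 | 1 |
| teal | 6.00 | 1 | 1 |

(scatter of a reading: 2 percentage points)

- part of the electrophile that has reacted at 8.0 min
- share of the unused nucleophile that is free and not bound as protonated nucleophile, at 8.0 min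

- the earlier runs do not show how much of nucleophile is bound; that part of a forecast is a guess

Carry one rule: the ceiling S, the nucleophile charge over the electrophile charge, read as the most electrophile that charge can consume when nucleophile is the limiting reagent. In this flask nucleophile is the smaller charge, so S is 94.8 %.

Build the flask on S. Take first the main step alone, second order with apparent constant k. The first teal reading gives k of 0.397 M⁻¹ s⁻¹, and with it I reckon the flask at 94.4 %, close under S. Go round once more with a second process: the first grey reading, taken later and with other charges, gives k of 0.0844 M⁻¹ s⁻¹, lower, so one constant does not hold across these two readings. Take this as a slowing not yet named, put the lower k in, and my answer for the flask is 88.2 %. Add last the target, which reads 1 % in the grey run at 6.00 min. I treat any loss of target as coming after the electrophile has reacted, so I leave my number as it is. The readings do not show bound nucleophile, so the free share of the unused nucleophile stays a guess.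

The forecast, holding that the slowing “fits released acid tying up nucleophile reversibly”, gave 88 % and 15 %.

The flask gives 91.8 % of the electrophile reacted and a free share of 37.9 %.

    electrophile + nucleophile → acid set free + target (k = 0.903 M⁻¹ s⁻¹)
    nucleophile + acid set free ⇌ protonated nucleophile, settled at all times (K = 3400 M⁻¹)
    target → over-reaction product A (k = 0.0814 s⁻¹)
    acid set free → by-product carried off (k = 0.208 s⁻¹)
    target → over-reaction product B (k = 2.00 × 10⁻⁵ s⁻¹)

This flask has not come to rest at 8.0 min. It stands 3 percentage points under S, which on the electrophile charge is 0.00756 M. That gap is the unused nucleophile: 0.00286 M free and 0.00470 M as protonated nucleophile. By 80.0 min the reacted part reaches 94.8 %, with nucleophile at 0 % and protonated nucleophile at 0 M, and 5.20 % of the electrophile is left.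

In the flask with 1.0 M of electrophile, S is 23.7 %. The computed answer there is 23.7 %.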